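**Retrosynthetic overview**
- The strategy rests on the O1–C2 benzylic aryl ether of the dihydrofuran ring (O1, C2, C3, C3a, C7a), in which ring A on C2 is cis to the CH2OH on C3. This bond is made last within that ring, by SN2 inversion of a syn-aldol carbinol.
- Late disconnections: the three protecting groups, then the bond from C5 of ring B to C1 of the furofuran, giving arylzinc 31 (fragment 1) and anomeric bromide 29 (fragment 2).
- Fragment 1: ring C by Mitsunobu closure of phenol 15. C2–C3 and both stereocentres come from an Evans syn-aldol of arylacetyl imide 8 with O-tosylvanillin 10.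
- Fragment 2: conjugate addition/aldol on menthyloxybutenolide 18, reduction, benzylic-cation closure of ring E (step 14), then lactol ring D (step 15).
- Ring order: E, D (fragment 2); C (fragment 1, step 11); union in step 19 by convex-face arylation of the bicyclic oxocarbenium ion.

Key step: step 11

Remark: ring A = guaiacyl ring on C2, ring B = benzo ring and ring C = dihydrofuran ring of the dihydrobenzofuran, rings D and E = the two tetrahydrofurans of the dioxabicyclo[3.3.0]octane, ring F = syringyl ring; butenolide 18 is assumed purchasable (otherwise it is made from furfural and l-menthol).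

**Fragment 1 (steps 1–11)**

Step 1
Reactants: 1 5-bromo-2-hydroxy-3-methoxybenzaldehyde
Product: 2 2-(allyloxy)-5-bromo-3-methoxybenzaldehyde
Conditions: allyl bromide, K2CO3, DMF, rt
Reagents that add atoms: allyl bromide C=CCBr
Why: Williamson O-alkylation of the phenoxide masks the ring B phenol with a group that can later be removed without acid, strong base or hydrogen.

Step 2
Reactants: 2 2-(allyloxy)-5-bromo-3-methoxybenzaldehyde
Product: 3 2-(allyloxy)-5-bromo-1-methoxy-3-(2-methoxyvinyl)benzene (E/Z mixture)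
Conditions: MeOCH2PPh3Cl, KOtBu, THF, 0 °C to rt
Reagents that add atoms: (methoxymethyl)triphenylphosphonium chloride COC[P+](c1ccccc1)(c1ccccc1)c1ccccc1.[Cl-]
Why: Wittig methoxymethylenation of a non-enolisable benzaldehyde adds the one carbon needed for the arylacetic acid; the alkene geometry is irrelevant.

Step 3
Reactants: 3 the enol ether
Product: 4 2-[2-(allyloxy)-5-bromo-3-methoxyphenyl]acetaldehyde (used crude)
Conditions: 2 M HCl, THF, 50 °C
Reagents that add atoms: water O
Why: Acid hydrolysis of the enol ether should release the arylacetaldehyde while the allyl aryl ether, the methyl ether and the bromide are inert.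

Step 4
Reactants: 4 the arylacetaldehyde
Product: 5 2-[2-(allyloxy)-5-bromo-3-methoxyphenyl]acetic acid
Conditions: NaClO2, NaH2PO4, 2-methyl-2-butene, t-BuOH/H2O, rt
Reagents that add atoms: sodium chlorite [Na+].[O-]Cl=O
Why: Pinnick oxidation converts the sensitive aldehyde into the acid under buffered conditions, the alkene scavenger protecting the allyl group from hypochlorite.

Step 5
Reactants: 5 the arylacetic acid; 6 (R)-4-benzyl-2-oxazolidinone
Product: 8 (R)-3-{2-[2-(allyloxy)-5-bromo-3-methoxyphenyl]acetyl}-4-benzyloxazolidin-2-one, via mixed pivalic anhydride 7 (not isolated)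
Conditions: PivCl, Et3N, THF, −20 °C; then 6, LiCl, rt
Reagents that add atoms: none
Why: N-acylation of the oxazolidinone through the mixed anhydride with LiCl activation is the standard entry to arylacetyl imides and avoids strong base.

Step 6
Reactants: 9 vanillin
Product: 10 4-formyl-2-methoxyphenyl 4-methylbenzenesulfonate
Conditions: TsCl, Et3N, DMAP (cat.), CH2Cl2, 0 °C to rt
Reagents that add atoms: 4-toluenesulfonyl chloride Cc1ccc(cc1)S(=O)(=O)Cl
Why: Sulfonylation of the phenol gives an aldehyde whose para oxygen is no longer a donor, which is needed both for the aldol and for step 11.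

Step 7
Reactants: 8 the arylacetyl imide; 10 O-tosylvanillin
Product: 12 (R)-4-benzyl-3-[(2R,3R)-2-(2-allyloxy-5-bromo-3-methoxyphenyl)-3-hydroxy-3-(3-methoxy-4-tosyloxyphenyl)propanoyl]oxazolidin-2-one, via dibutylboron Z-enolate 11 (not isolated)
Conditions: Bu2BOTf, i-Pr2NEt, CH2Cl2, −78 to 0 °C; 10, −78 to 0 °C; pH 7 buffer, MeOH, H2O2
Reagents that add atoms: none
Why: Evans syn-aldol, in which the Z-boron enolate reacts through a Zimmerman–Traxler chair on the face away from the benzyl group of the (R)-auxiliary, setting both new centres as (2R,3R) with aryl and hydroxyl syn.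

Step 8
Reactants: 12 the syn-aldol adduct
Product: 13 4-[(1R,2S)-2-(2-allyloxy-5-bromo-3-methoxyphenyl)-1,3-dihydroxypropyl]-2-methoxyphenyl 4-methylbenzenesulfonate
Conditions: LiBH4, MeOH (1 equiv), THF, 0 °C
Reagents that add atoms: none
Why: Reductive cleavage of the imide gives the 1,3-diol and removes the epimerisable α-aryl carbonyl at once; aryl sulfonate and bromide are inert to LiBH4.

Step 9
Reactants: 13 the diol
Product: 14 4-[(1R,2S)-2-(2-allyloxy-5-bromo-3-methoxyphenyl)-3-(tert-butyldimethylsilyloxy)-1-hydroxypropyl]-2-methoxyphenyl 4-methylbenzenesulfonate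
Conditions: TBSCl, imidazole, CH2Cl2, 0 °C
Reagents that add atoms: tert-butyldimethylsilyl chloride CC(C)(C)[Si](C)(C)Cl
Why: Silylation is selective for the primary hydroxyl over the hindered benzylic one, which blocks the alternative five-membered closure onto C3–CH2.

Step 10
Reactants: 14 the allyl ether
Product: 15 4-[(1R,2S)-2-(5-bromo-2-hydroxy-3-methoxyphenyl)-3-(tert-butyldimethylsilyloxy)-1-hydroxypropyl]-2-methoxyphenyl 4-methylbenzenesulfonate
Conditions: Pd(PPh3)4 (5 mol%), morpholine, THF, rt
Reagents that add atoms: none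
Why: Tsuji–Trost deallylation, in which the palladium catalyst ionises the allyl aryl ether and morpholine traps the allyl unit, while the electron-rich aryl bromide and the sulfonate do not react at room temperature.

Step 11
Reactants: 15 the syn phenol carbinol
Product: 16 4-[(2S,3S)-5-bromo-3-(tert-butyldimethylsilyloxymethyl)-7-methoxy-2,3-dihydrobenzofuran-2-yl]-2-methoxyphenyl 4-methylbenzenesulfonate (cis)
Conditions: PPh3, DIAD, toluene, 0 °C to rt
Reagents that add atoms: none
Why: PPh3 and DIAD form the betaine, which deprotonates the ring B phenol and converts the only free alcohol, the benzylic C2 carbinol, into its alkoxyphosphonium ion, and the ortho phenoxide then expels Ph3P=O from the back side. The closest known reaction type is the Mitsunobu cycloetherification of 2-(2-hydroxyaryl)ethanols to 2-substituted 2,3-dihydrobenzofurans. Ring C (O1, C2, C3, C3a, C7a) closes in a 5-exo-tet mode by forming O1–C2. C2 is set by stereospecific inversion of the (1R) carbinol from the auxiliary-controlled aldol while C3 is carried over unchanged, so the syn diol gives the (2S,3S) cis ring. The step needs a clean SN2 course against ionisation to a benzylic cation (which would leak to the trans isomer) and against elimination to the stilbene; the sulfonate on the para oxygen of ring A removes the donor that would stabilise the cation, the medium is neutral and of low polarity, and the primary hydroxyl is silylated.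

**Fragment 2 (steps 12–18)**

Step 12
Reactants: 17 1,3-dithiane; 18 (5R)-5-[(1R,2S,5R)-menthyloxy]-2(5H)-furanone; 19 4-benzyloxy-3,5-dimethoxybenzaldehyde
Product: 22 (3S,4R,5R)-3-[(4-benzyloxy-3,5-dimethoxyphenyl)(hydroxy)methyl]-4-(1,3-dithian-2-yl)-5-menthyloxydihydrofuran-2(3H)-one (carbinol epimers), via 2-lithio-1,3-dithiane 20 (not isolated), via lithium lactone enolate 21 (not isolated)
Conditions: 17, n-BuLi, THF, −30 °C; 18, −78 °C; 19, −78 °C; AcOH quench
Reagents that add atoms: none
Why: Tandem Michael–aldol, in which the sulfur-stabilised anion adds 1,4 anti to the menthyloxy group (sets C4) and the enolate adds to the aldehyde anti to the new C4 substituent (sets C3); the carbinol centre is left uncontrolled because step 14 erases it.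

Step 13
Reactants: 22 the lactone acetal
Product: 23 (2R,3R)-2-[(4-benzyloxy-3,5-dimethoxyphenyl)(hydroxy)methyl]-3-(1,3-dithian-2-yl)butane-1,4-diol (carbinol epimers)
Conditions: LiAlH4, THF, 0 °C to rt
Reagents that add atoms: none
Why: Hydride reduces the lactone and, after collapse of the acetal carbon to an aldehyde with loss of menthol, that carbon as well, giving the triol with dithiane and benzyl ether intact.

Step 14
Reactants: 23 the triol
Product: 24 [(2S,3R,4R)-2-(4-benzyloxy-3,5-dimethoxyphenyl)-4-(1,3-dithian-2-yl)tetrahydrofuran-3-yl]methanol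
Conditions: BF3·OEt2, CH2Cl2, −20 to 0 °C
Reagents that add atoms: none
Why: SN1 cycloetherification in which both carbinol epimers ionise to one electron-rich benzylic cation that is captured by the C4 hydroxyl to form ring E, the aryl group settling trans to the neighbouring CH2OH (sets C2 as S); the other hydroxyl could only form an oxetane.

Step 15
Reactants: 24 the dithiane
Product: 26 (3aR,4S,6aR)-4-(4-benzyloxy-3,5-dimethoxyphenyl)tetrahydro-1H,3H-furo[3,4-c]furan-1-ol (anomers), via hydroxy aldehyde 25 (not isolated)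
Conditions: MeI, CaCO3, MeCN/H2O, 45 °C
Reagents that add atoms: water O
Why: S-Methylation and hydrolysis unmask the aldehyde without an oxidant, and the cis CH2OH adds to it at once to close ring D as the cis-fused lactol.

Step 16
Reactants: 26 the benzyl ether lactol
Product: 27 (3aR,4S,6aR)-4-(4-hydroxy-3,5-dimethoxyphenyl)tetrahydro-1H,3H-furo[3,4-c]furan-1-ol (anomers)
Conditions: H2 (1 atm), Pd/C (10 wt%), EtOAc, rt
Reagents that add atoms: none
Why: Hydrogenolysis of the O-benzyl group should be much faster than cleavage of the cyclic benzylic ether, and it is done here so that no hydrogenation is needed after the union.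

Step 17
Reactants: 27 the phenol lactol
Product: 28 (3aR,4S,6aR)-4-(4-acetoxy-3,5-dimethoxyphenyl)tetrahydro-1H,3H-furo[3,4-c]furan-1-yl acetate (anomers)
Conditions: Ac2O, pyridine, DMAP (cat.), CH2Cl2, 0 °C to rt
Reagents that add atoms: acetic anhydride CC(=O)OC(C)=O
Why: Acetylation gives the anomeric leaving group and at the same time turns the ring F oxygen into a poor donor, so the ring E benzylic ether resists the Lewis acids of steps 18 and 19.

Step 18
Reactants: 28 the diacetate
Product: 29 (3aR,4S,6aR)-4-(4-acetoxy-3,5-dimethoxyphenyl)-1-bromotetrahydro-1H,3H-furo[3,4-c]furan (anomers, used crude)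
Conditions: TMSBr, CH2Cl2, 0 °C; evaporate
Reagents that add atoms: bromotrimethylsilane C[Si](C)(C)Br
Why: Exchange of an anomeric acetate for bromide with TMSBr is standard for lactol acetates, and the aryl acetate and aryl methyl ethers are not touched at 0 °C.

**Union and deprotection (steps 19–21)**

Step 19
Reactants: 16 the aryl bromide; 29 the anomeric bromide
Product: 32 4-[(2S,3S)-5-[(1S,3aR,4S,6aR)-4-(4-acetoxy-3,5-dimethoxyphenyl)tetrahydro-1H,3H-furo[3,4-c]furan-1-yl]-3-(tert-butyldimethylsilyloxymethyl)-7-methoxy-2,3-dihydrobenzofuran-2-yl]-2-methoxyphenyl 4-methylbenzenesulfonate, via aryllithium 30 (not isolated), via arylzinc bromide 31 (not isolated)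
Conditions: 16, n-BuLi, THF, −78 °C; ZnBr2, −78 to 0 °C; 29, toluene, −40 °C to rt
Reagents that add atoms: none
Why: Bromine–lithium exchange at −78 °C outruns attack on the sulfonate, ZnBr2 gives an ester-tolerant arylzinc, and the α-bromo ether ionises to the bicyclic oxocarbenium ion that is arylated on its convex face, as in the arylzinc C-arylation of furanosyl and pyranosyl halides, which places ring B exo (1S).

Step 20
Reactants: 32 the coupled tosylate acetate
Product: 33 4-[(1S,3aR,4S,6aR)-4-[(2S,3S)-3-(tert-butyldimethylsilyloxymethyl)-2-(4-hydroxy-3-methoxyphenyl)-7-methoxy-2,3-dihydrobenzofuran-5-yl]tetrahydro-1H,3H-furo[3,4-c]furan-1-yl]-2,6-dimethoxyphenol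
Conditions: Mg turnings, MeOH, rt
Reagents that add atoms: none
Why: Electron transfer from magnesium cleaves the aryl S–O bond and the Mg(OMe)2 formed methanolyses the aryl acetate, both at room temperature, where the para-hydroxybenzylic ethers should not epimerise.

Step 21
Reactants: 33 the silyl ether
Product: 34 the target, CNP0126146.1
Conditions: TBAF, AcOH, THF, 0 °C to rt
Reagents that add atoms: none
Why: Buffered fluoride removes the primary silyl ether without acid, which would threaten the cis ring C and the furofuran once the phenols are free.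

**Compound list**
1 | 5-bromo-2-hydroxy-3-methoxybenzaldehyde | COc1cc(Br)cc(C=O)c1O | starting material
2 | 2-(allyloxy)-5-bromo-3-methoxybenzaldehyde | COc1cc(Br)cc(C=O)c1OCC=C | intermediate
3 | 2-(allyloxy)-5-bromo-1-methoxy-3-(2-methoxyvinyl)benzene (E/Z) | COC=Cc1cc(Br)cc(OC)c1OCC=C | intermediate
4 | 2-[2-(allyloxy)-5-bromo-3-methoxyphenyl]acetaldehyde | O=CCc1cc(Br)cc(OC)c1OCC=C | intermediate
5 | 2-[2-(allyloxy)-5-bromo-3-methoxyphenyl]acetic acid | OC(=O)Cc1cc(Br)cc(OC)c1OCC=C | intermediate
6 | (R)-4-benzyl-2-oxazolidinone | O=C1N[C@H](Cc2ccccc2)CO1 | starting material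
7 | mixed anhydride of 5 with pivalic acid | CC(C)(C)C(=O)OC(=O)Cc1cc(Br)cc(OC)c1OCC=C | intermediate
8 | (R)-3-{2-[2-(allyloxy)-5-bromo-3-methoxyphenyl]acetyl}-4-benzyloxazolidin-2-one | COc1cc(Br)cc(CC(=O)N2[C@H](Cc3ccccc3)COC2=O)c1OCC=C | intermediate
9 | vanillin | COc1cc(C=O)ccc1O | starting material
10 | 4-formyl-2-methoxyphenyl 4-methylbenzenesulfonate | COc1cc(C=O)ccc1OS(=O)(=O)c1ccc(C)cc1 | intermediate
11 | dibutylboron Z-enolate of 8 | CCCCB(CCCC)O/C(=C\c1cc(Br)cc(OC)c1OCC=C)N1[C@H](Cc2ccccc2)COC1=O | intermediate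
12 | (2R,3R) syn-aldol imide | COc1cc([C@H](O)[C@H](C(=O)N3[C@H](Cc4ccccc4)COC3=O)c2cc(Br)cc(OC)c2OCC=C)ccc1OS(=O)(=O)c1ccc(C)cc1 | intermediate
13 | (1R,2S) 1,3-diol | COc1cc([C@H](O)[C@H](CO)c2cc(Br)cc(OC)c2OCC=C)ccc1OS(=O)(=O)c1ccc(C)cc1 | intermediate
14 | (1R,2S) primary silyl ether, allyl-protected | COc1cc([C@H](O)[C@H](CO[Si](C)(C)C(C)(C)C)c2cc(Br)cc(OC)c2OCC=C)ccc1OS(=O)(=O)c1ccc(C)cc1 | intermediate
15 | (1R,2S) syn phenol carbinol (key-step precursor) | COc1cc([C@H](O)[C@H](CO[Si](C)(C)C(C)(C)C)c2cc(Br)cc(OC)c2O)ccc1OS(=O)(=O)c1ccc(C)cc1 | intermediate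
16 | (2S,3S) cis-5-bromo-2,3-dihydrobenzofuran (key-step product) | COc1cc([C@H]2Oc3c(OC)cc(Br)cc3[C@H]2CO[Si](C)(C)C(C)(C)C)ccc1OS(=O)(=O)c1ccc(C)cc1 | intermediate
17 | 1,3-dithiane | C1CSCSC1 | starting material
18 | (5R)-5-[(1R,2S,5R)-menthyloxy]-2(5H)-furanone | O=C1O[C@@H](O[C@@H]2C[C@H](C)CC[C@H]2C(C)C)C=C1 | starting material
19 | 4-benzyloxy-3,5-dimethoxybenzaldehyde | COc1cc(C=O)cc(OC)c1OCc1ccccc1 | starting material
20 | 2-lithio-1,3-dithiane | [Li]C1SCCCS1 | intermediate
21 | lithium enolate of the 4-dithianyl-5-menthyloxy lactone | [Li]OC1=C[C@@H](C2SCCCS2)[C@H](O[C@@H]2C[C@H](C)CC[C@H]2C(C)C)O1 | intermediate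
22 | (3S,4R,5R) Michael–aldol lactone (carbinol epimers) | O=C1O[C@@H](O[C@@H]2C[C@H](C)CC[C@H]2C(C)C)[C@H](C2SCCCS2)[C@H]1C(O)c1cc(OC)c(OCc2ccccc2)c(OC)c1 | intermediate
23 | (2R,3R) triol (carbinol epimers) | OC[C@H](C(O)c1cc(OC)c(OCc2ccccc2)c(OC)c1)[C@H](CO)C1SCCCS1 | intermediate
24 | [(2S,3R,4R)-2-aryl-4-(1,3-dithian-2-yl)tetrahydrofuran-3-yl]methanol | OC[C@H]1[C@@H](C2SCCCS2)CO[C@@H]1c1cc(OC)c(OCc2ccccc2)c(OC)c1 | intermediate
25 | (3R,4R,5S)-5-aryl-4-(hydroxymethyl)tetrahydrofuran-3-carbaldehyde | OC[C@H]1[C@@H](C=O)CO[C@@H]1c1cc(OC)c(OCc2ccccc2)c(OC)c1 | intermediate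
26 | (3aR,4S,6aR) benzyl-protected furofuran lactol (anomers) | OC1OC[C@H]2[C@@H]1CO[C@@H]2c1cc(OC)c(OCc2ccccc2)c(OC)c1 | intermediate
27 | (3aR,4S,6aR) phenol lactol (anomers) | OC1OC[C@H]2[C@@H]1CO[C@@H]2c1cc(OC)c(O)c(OC)c1 | intermediate
28 | (3aR,4S,6aR) lactol diacetate (anomers) | CC(=O)OC1OC[C@H]2[C@@H]1CO[C@@H]2c1cc(OC)c(OC(C)=O)c(OC)c1 | intermediate
29 | (3aR,4S,6aR) anomeric bromide (anomers) | BrC1OC[C@H]2[C@@H]1CO[C@@H]2c1cc(OC)c(OC(C)=O)c(OC)c1 | intermediate
30 | aryllithium from 16 | COc1cc([C@H]2Oc3c(OC)cc([Li])cc3[C@H]2CO[Si](C)(C)C(C)(C)C)ccc1OS(=O)(=O)c1ccc(C)cc1 | intermediate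
31 | arylzinc bromide from 16 | COc1cc([C@H]2Oc3c(OC)cc([Zn]Br)cc3[C@H]2CO[Si](C)(C)C(C)(C)C)ccc1OS(=O)(=O)c1ccc(C)cc1 | intermediate
32 | coupled product (OTs, OAc, OTBS) | COc1cc([C@H]2Oc3c(OC)cc([C@H]4OC[C@H]5[C@@H]4CO[C@@H]5c4cc(OC)c(OC(C)=O)c(OC)c4)cc3[C@H]2CO[Si](C)(C)C(C)(C)C)ccc1OS(=O)(=O)c1ccc(C)cc1 | intermediate
33 | bisphenol silyl ether | COc1cc([C@H]2Oc3c(OC)cc([C@H]4OC[C@H]5[C@@H]4CO[C@@H]5c4cc(OC)c(O)c(OC)c4)cc3[C@H]2CO[Si](C)(C)C(C)(C)C)ccc1O | intermediate
34 | CNP0126146.1 | COc1cc([C@H]2Oc3c(OC)cc([C@H]4OC[C@H]5[C@@H]4CO[C@@H]5c4cc(OC)c(O)c(OC)c4)cc3[C@H]2CO)ccc1O | target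

**Step count**
- Total: 21 steps.
- Longest linear sequence: 13 steps (steps 1–5, 7–11, 19–21).

**Steps most likely to fail**

Step 11. The activated benzylic carbinol may ionise or lose a proton before the phenoxide attacks, which would erode the inversion at C2 (leak to the trans ring) or give the stilbene. The fallback sets out from 14. The secondary alcohol is converted with MsCl and Et3N in CH2Cl2 at −20 °C into (1R,2S)-2-(2-allyloxy-5-bromo-3-methoxyphenyl)-3-(tert-butyldimethylsilyloxy)-1-(3-methoxy-4-tosyloxyphenyl)propyl methanesulfonate F1. Pd(PPh3)4 with K2CO3 in MeOH/THF then removes the allyl group, and the free phenoxide displaces the preformed sulfonate with inversion (anionic Williamson closure in place of redox condensation). This returns to the route at 16.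

Step 19. Capture of the oxocarbenium ion by the arylzinc may be slow, so that 29 loses HBr to the enol ether, or the zinc salts may epimerise the new benzylic ether. The fallback sets out from 16 and 26 and forms the same bond by carbonyl addition.
- 16 is converted by n-BuLi and MgBr2·OEt2 into the arylmagnesium bromide, which adds to the open hydroxy-aldehyde form of lactol 26 (first deprotonated with i-PrMgCl) to give the benzylic diol F2 (carbinol epimers).
- BF3·OEt2 at low temperature closes ring D through the ring B-stabilised benzylic cation, which should favour the exo aryl under kinetic control, giving the benzyl-protected furofuran F3.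
- H2 with Pd/C gives the ring F phenol F4, and Mg in MeOH removes the sulfonate, returning to the route at 33.

Step 12. The dithianyl anion may add 1,2 to the lactone carbonyl or abstract the acetal proton instead of adding 1,4. The fallback sets out from 18 and 19 and uses a softer, bulkier acid-level synthon.
- Tris(methylthio)methyllithium adds 1,4 and the enolate is trapped with 19 to give the orthothioester lactone F5.
- LiAlH4 gives the triol F6, and BF3·OEt2 closes ring E to the tetrahydrofuran orthothioester F7.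
- HgCl2 and HgO in aqueous MeCN hydrolyse the orthothioester, and the acid lactonises onto the cis CH2OH to give (3aR,4S,6aR)-4-(4-benzyloxy-3,5-dimethoxyphenyl)tetrahydro-1H,3H-furo[3,4-c]furan-1-one F8.
- i-Bu2AlH at −78 °C reduces F8 to the lactol, returning to the route at 26.

**Further compounds**
F1 | step 11 | benzylic methanesulfonate of 14 | COc1cc([C@H](OS(C)(=O)=O)[C@H](CO[Si](C)(C)C(C)(C)C)c2cc(Br)cc(OC)c2OCC=C)ccc1OS(=O)(=O)c1ccc(C)cc1
F2 | step 19 | benzylic diol from Grignard addition to lactol 26 (carbinol epimers) | COc1cc([C@H]2Oc3c(OC)cc(C(O)[C@H]4CO[C@H](c5cc(OC)c(OCc6ccccc6)c(OC)c5)[C@H]4CO)cc3[C@H]2CO[Si](C)(C)C(C)(C)C)ccc1OS(=O)(=O)c1ccc(C)cc1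
F3 | step 19 | benzyl-protected coupled furofuran | COc1cc([C@H]2Oc3c(OC)cc([C@H]4OC[C@H]5[C@@H]4CO[C@@H]5c4cc(OC)c(OCc5ccccc5)c(OC)c4)cc3[C@H]2CO[Si](C)(C)C(C)(C)C)ccc1OS(=O)(=O)c1ccc(C)cc1
F4 | step 19 | coupled furofuran with free ring F phenol | COc1cc([C@H]2Oc3c(OC)cc([C@H]4OC[C@H]5[C@@H]4CO[C@@H]5c4cc(OC)c(O)c(OC)c4)cc3[C@H]2CO[Si](C)(C)C(C)(C)C)ccc1OS(=O)(=O)c1ccc(C)cc1
F5 | step 12 | orthothioester Michael–aldol lactone (carbinol epimers) | O=C1O[C@@H](O[C@@H]2C[C@H](C)CC[C@H]2C(C)C)[C@H](C(SC)(SC)SC)[C@H]1C(O)c1cc(OC)c(OCc2ccccc2)c(OC)c1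
F6 | step 12 | orthothioester triol (carbinol epimers) | OC[C@H](C(O)c1cc(OC)c(OCc2ccccc2)c(OC)c1)[C@H](CO)C(SC)(SC)SC
F7 | step 12 | tetrahydrofuran orthothioester | OC[C@H]1[C@@H](C(SC)(SC)SC)CO[C@@H]1c1cc(OC)c(OCc2ccccc2)c(OC)c1
F8 | step 12 | furofuranone lactone | O=C1OC[C@H]2[C@@H]1CO[C@@H]2c1cc(OC)c(OCc2ccccc2)c(OC)c1
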